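**Strategy.** The seven-membered ring is closed at a fully unsaturated oxidation level. The bond between C-9 of the dihydrophenanthrene (the methine shared by the six- and seven-membered rings) and the fused catechol ring C is formed as a biaryl-type bond by palladium-catalysed intramolecular C–H arylation of a phenanthren-9-yl triflate. The precursor carries at C-8 a 2,2-bis(3,4-dimethoxyphenyl)vinyl arm: because the diarylmethine carbon of the target bears two identical rings (C and pendant D), this arm has no E/Z isomers and one ring always lies cis to the triflate. The product is a masked dibenzotropylium ion, which allows enantioselective reduction at C-9 and then hydrogenation of the remaining alkene from the convex face.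

Key step: step 5

Remark on the chemistry: the starting materials of steps 1 to 3 are taken as commercial. Phenanthrene numbering puts the later methine at C-9, the arm on C-8 and the methoxy groups on C-2, C-4 and C-6. Ring letters: A = dimethoxy ring of the phenanthrene, E = its monomethoxy ring, C = the aryl ring that becomes fused, D = the pendant aryl ring.

Step 1
Reactants: 1 methyl 2-hydroxy-4-methoxy-6-methylbenzoate (sparassol)
Product: 2 methyl 4-methoxy-2-methyl-6-[(trifluoromethanesulfonyl)oxy]benzoate
Conditions: Tf2O, pyridine, CH2Cl2, 0 °C → rt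
Reagents that add atoms: trifluoromethanesulfonic anhydride, O=S(=O)(OS(=O)(=O)C(F)(F)F)C(F)(F)F
Why: O-sulfonylation of the salicylate phenol with triflic anhydride and pyridine is a standard aryl triflate synthesis that leaves the ester and the methyl ether untouched.

Step 2
Reactants: 2 methyl 4-methoxy-2-methyl-6-[(trifluoromethanesulfonyl)oxy]benzoate; 3 1-bromo-2,4-dimethoxy-6-methylbenzene
Product: 5 methyl 2',4',5-trimethoxy-3,6'-dimethyl[1,1'-biphenyl]-2-carboxylate, via arylzinc chloride 4 (not isolated)
Conditions: 3, n-BuLi, THF, −78 °C; ZnCl2, −78 °C → rt; then 2, Pd(OAc)2 (cat.), SPhos (cat.), THF, 65 °C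
Reagents that add atoms: zinc chloride, Cl[Zn]Cl (zinc and chlorine of intermediate 4 only)
Why: Bromine–lithium exchange and transmetalation give an arylzinc that should undergo Negishi coupling with the ortho-ester aryl triflate, a reaction type established with biarylphosphine ligands for tri-ortho-substituted biaryls.

Step 3
Reactants: 5 methyl 2',4',5-trimethoxy-3,6'-dimethyl[1,1'-biphenyl]-2-carboxylate; 6 bis(3,4-dimethoxyphenyl)methanone
Product: 8 methyl 3-[2,2-bis(3,4-dimethoxyphenyl)ethenyl]-2',4',5-trimethoxy-6'-methyl[1,1'-biphenyl]-2-carboxylate, via lithium alkoxide of carbinol 7 (not isolated)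
Conditions: LiN(iPr)2 (1.1 equiv), THF, −78 °C; 6, −78 → −20 °C; then MsCl, Et3N, −20 → 0 °C
Reagents that add atoms: none
Why: Lateral lithiation of the o-toluate methyl group (the only acidic benzylic position at −78 °C), 1,2-addition to the diaryl ketone and E1 dehydration of the tertiary mesylate toward the only β-hydrogens should give the alkene, which has no E/Z isomers because both aryl groups are the same.

Step 4
Reactants: 8 methyl 3-[2,2-bis(3,4-dimethoxyphenyl)ethenyl]-2',4',5-trimethoxy-6'-methyl[1,1'-biphenyl]-2-carboxylate
Product: 10 8-[2,2-bis(3,4-dimethoxyphenyl)ethenyl]-2,4,6-trimethoxyphenanthren-9-yl trifluoromethanesulfonate, via lithium phenanthrolate 9 (not isolated)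
Conditions: LiN(iPr)2 (3 equiv), THF, −78 → 0 °C; then PhNTf2 (excess), 0 °C → rt
Reagents that add atoms: N-phenylbis(trifluoromethanesulfonimide), O=S(=O)(N(c1ccccc1)S(=O)(=O)C(F)(F)F)C(F)(F)F
Why: Ester-directed remote lateral metalation of the 6'-methyl group and intramolecular Claisen-type acylation (the anionic ring closure of 2'-methylbiaryl-2-carboxylic acid derivatives to phenanthren-9-ols) place the oxygen on the carbon attached to ring E without regiochemical ambiguity, and the phenanthrolate is O-sulfonylated in the same flask.

Step 5
Reactants: 10 8-[2,2-bis(3,4-dimethoxyphenyl)ethenyl]-2,4,6-trimethoxyphenanthren-9-yl trifluoromethanesulfonate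
Product: 11 achiral hexadehydro heptamethyl ether (2,4,6-trimethoxyphenanthrene whose C-9 is bonded to C-2 of a 4,5-dimethoxy-1,2-phenylene, ring C, and whose C-8 carries CH= double-bonded to a carbon that bears ring D and is bonded to C-1 of the same phenylene)
Conditions: Pd(OAc)2 (5 mol %), PCy3·HBF4 (10 mol %), K2CO3, PivOH (30 mol %), DMA, 110 °C
Reagents that add atoms: none
Why: Zerovalent palladium formed in the flask adds oxidatively into the C-9 triflate, carbonate/pivalate-assisted concerted metalation–deprotonation then takes the C-6' hydrogen of the dimethoxyphenyl group held cis to the phenanthrene, and reductive elimination forms the C-9–aryl bond. The closest known reaction type is the intramolecular direct arylation of aryl halides and triflates under Pd/PCy3/pivalate conditions, which closes six- and seven-membered biaryl rings. The seven-membered ring is closed by C–C reductive elimination from an eight-membered diarylpalladium species, formally a 7-exo attack on the arene; a Heck-type five-ring closure is disfavoured because the alkene carbon within reach is fully substituted. No stereocentre is formed, since the step is run at the planar oxidation level on purpose. The selectivity needed is C-6' over C-2' of the reacting ring and the cis over the trans aryl group: C-2' is flanked by a methoxy group and the alkene carbon, and the trans ring cannot reach C-9.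

Step 6
Reactants: 11 achiral hexadehydro heptamethyl ether
Product: 12 (9R)-9,10-dihydro derivative of 11 (C-9 is CH bonded to ring C, C-10 is CH2, the C=C of the seven-membered ring is retained)
Conditions: chiral BINOL-derived N-triflylphosphoramide with 3,3'-bis(2,4,6-triisopropylphenyl) groups (10 mol %, antipode chosen by screening), Hantzsch ester (1.1 equiv), toluene, 40 °C
Reagents that add atoms: none
Why: Proposed new method: protonation of 11 at C-10 by the chiral acid merges the phenanthrene 9,10-bond and the styrenic bond into a 6π dibenzotropylium ion paired with the chiral anion, and the Hantzsch ester should deliver hydride to C-9 on one face of this ion pair, which sets the (R)-methine under catalyst control; the closest known reaction types are the chiral phosphoric acid/Hantzsch ester transfer hydrogenation of benzopyrylium ions and the hydride reduction of tropylium ions by 1,4-dihydropyridines.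

Step 7
Reactants: 12 (9R)-9,10-dihydro derivative of 11
Product: 13 hepta-O-methyl ether of the target (seven-membered-ring C=C saturated to CH2–CH(3,4-dimethoxyphenyl); R at C-9, S at the diarylmethine)
Conditions: H2 (5 bar), 10% Pd on carbon, EtOAc/MeOH, rt
Reagents that add atoms: none
Why: Heterogeneous catalytic hydrogenation of the triaryl alkene in the boat-shaped dibenzocycloheptene should occur on the exposed convex face, the one that carries the axial C-9 hydrogen, so the new diarylmethine hydrogen is cis to H-9 and the centre is (S) by substrate control.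

Step 8
Reactants: 13 hepta-O-methyl ether of the target
Product: 14 target CNP0306974.1 (heptaphenol; R at C-9, S at the diarylmethine)
Conditions: BBr3 (excess), CH2Cl2, −78 °C → rt; then MeOH, H2O
Reagents that add atoms: none
Why: Boron tribromide cleaves all seven aryl methyl ethers by Lewis acid-assisted SN2 demethylation, and the two benzylic stereocentres carry no leaving group and should not ionise at low temperature.

**Compound list**

1 | methyl 2-hydroxy-4-methoxy-6-methylbenzoate | COC(=O)c1c(C)cc(OC)cc1O | starting material
2 | methyl 4-methoxy-2-methyl-6-[(trifluoromethanesulfonyl)oxy]benzoate | COC(=O)c1c(C)cc(OC)cc1OS(=O)(=O)C(F)(F)F | intermediate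
3 | 1-bromo-2,4-dimethoxy-6-methylbenzene | Cc1cc(OC)cc(OC)c1Br | starting material
4 | (2,4-dimethoxy-6-methylphenyl)zinc chloride | Cc1cc(OC)cc(OC)c1[Zn]Cl | intermediate
5 | methyl 2',4',5-trimethoxy-3,6'-dimethyl[1,1'-biphenyl]-2-carboxylate | COC(=O)c1c(C)cc(OC)cc1-c1c(C)cc(OC)cc1OC | intermediate
6 | bis(3,4-dimethoxyphenyl)methanone | COc1ccc(cc1OC)C(=O)c1ccc(OC)c(OC)c1 | starting material
7 | methyl 3-[2,2-bis(3,4-dimethoxyphenyl)-2-hydroxyethyl]-2',4',5-trimethoxy-6'-methyl[1,1'-biphenyl]-2-carboxylate (present as its lithium alkoxide) | COC(=O)c1c(CC(O)(c2ccc(OC)c(OC)c2)c2ccc(OC)c(OC)c2)cc(OC)cc1-c1c(C)cc(OC)cc1OC | intermediate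
8 | methyl 3-[2,2-bis(3,4-dimethoxyphenyl)ethenyl]-2',4',5-trimethoxy-6'-methyl[1,1'-biphenyl]-2-carboxylate | COC(=O)c1c(C=C(c2ccc(OC)c(OC)c2)c2ccc(OC)c(OC)c2)cc(OC)cc1-c1c(C)cc(OC)cc1OC | intermediate
9 | 8-[2,2-bis(3,4-dimethoxyphenyl)ethenyl]-2,4,6-trimethoxyphenanthren-9-ol (present as its lithium salt) | COc1cc(C=C(c2ccc(OC)c(OC)c2)c2ccc(OC)c(OC)c2)c2c(O)cc3cc(OC)cc(OC)c3c2c1 | intermediate
10 | 8-[2,2-bis(3,4-dimethoxyphenyl)ethenyl]-2,4,6-trimethoxyphenanthren-9-yl trifluoromethanesulfonate | COc1cc(C=C(c2ccc(OC)c(OC)c2)c2ccc(OC)c(OC)c2)c2c(OS(=O)(=O)C(F)(F)F)cc3cc(OC)cc(OC)c3c2c1 | intermediate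
11 | achiral hexadehydro heptamethyl ether (phenanthrene fused through C-8 and C-9 to an unsaturated seven-membered ring that carries ring C and ring D) | COc1cc(OC)c2c(c1)cc1-c3cc(OC)c(OC)cc3C(c3ccc(OC)c(OC)c3)=Cc3cc(OC)cc2c31 | intermediate
12 | (9R)-9,10-dihydro derivative of 11 | COc1cc(OC)c2c(c1)C[C@@H]1c3cc(OC)c(OC)cc3C(c3ccc(OC)c(OC)c3)=Cc3cc(OC)cc-2c31 | intermediate
13 | hepta-O-methyl ether of the target (R at C-9, S at the diarylmethine) | COc1cc(OC)c2c(c1)C[C@@H]1c3cc(OC)c(OC)cc3[C@H](c3ccc(OC)c(OC)c3)Cc3cc(OC)cc-2c31 | intermediate
14 | CNP0306974.1 (heptaphenol; R at C-9, S at the diarylmethine) | Oc1cc(O)c2c(c1)C[C@@H]1c3cc(O)c(O)cc3[C@H](c3ccc(O)c(O)c3)Cc3cc(O)cc-2c31 | target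

**Step count.** Total: 8 steps. Longest linear sequence: 8 steps (1 → 14).

**Steps most likely to fail**

Step 6 (Proposed new method). The weakly basic arene may be protonated too little by the chiral acid, or hydride transfer inside the ion pair may discriminate the two faces poorly. The fallback uses known chemistry and sets out from 11. Ionic hydrogenation with CF3CO2H and Et3SiH in CH2Cl2 at 0 °C should reduce the 9,10-bond through the tropylium ion and then the alkene through the diarylmethyl cation, with hydride arriving on the convex face, to give the racemic hepta-O-methyl ether F1. Preparative chromatography on a chiral stationary phase separates it from the (9S) enantiomer of 13, F2, and the route is rejoined at 13.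

Step 5 (key step). Oxidative addition and C–H cleavage at the peri-crowded triflate may be slow, so that loss of the triflate by reduction competes. The fallback sets out from phenanthrol 9, isolated by a protic quench of step 4, and makes no new compound (F0). A Bradsher-type cyclodehydration with MsOH in HFIP/CH2Cl2 at rt lets the cis aryl group attack the protonated keto tautomer at C-9; loss of water through the tropylium ion and of H-10 then gives 11, where the route is rejoined.

Step 4. Remote deprotonation of the 6'-methyl group may be incomplete, or the amide base may attack the hindered ester. The fallback sets out from 8, which is converted with AlMe3/Et2NH in toluene at 90 °C into the N,N-diethylamide analogue of 8, F3. Amide-directed remote metalation with LiN(iPr)2 in THF at 0 °C → rt, followed by PhNTf2, then returns to the route at 10.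

**Further compounds**

F1 | step 6 | racemic hepta-O-methyl ether (13 and its enantiomer) | COc1cc(OC)c2c(c1)C[C@@H]1c3cc(OC)c(OC)cc3[C@H](c3ccc(OC)c(OC)c3)Cc3cc(OC)cc-2c31.COc1cc(OC)c2c(c1)C[C@H]1c3cc(OC)c(OC)cc3[C@@H](c3ccc(OC)c(OC)c3)Cc3cc(OC)cc-2c31
F2 | step 6 | (9S) enantiomer of 13 | COc1cc(OC)c2c(c1)C[C@H]1c3cc(OC)c(OC)cc3[C@@H](c3ccc(OC)c(OC)c3)Cc3cc(OC)cc-2c31
F0 | step 5 | none | none
F3 | step 4 | 3-[2,2-bis(3,4-dimethoxyphenyl)ethenyl]-N,N-diethyl-2',4',5-trimethoxy-6'-methyl[1,1'-biphenyl]-2-carboxamide | CCN(CC)C(=O)c1c(C=C(c2ccc(OC)c(OC)c2)c2ccc(OC)c(OC)c2)cc(OC)cc1-c1c(C)cc(OC)cc1OC
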